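**Assumption:** the SMILES is read as (3R,4Z,6R)-6-({4-[(1E)-but-1-en-1-yl]-2,5-dioxo-2,5-dihydrofuran-3-yl}methyl)oct-4-ene-1,3,4-tricarboxylic acid; "C3, C4, C6" below use this numbering. Reagents without a number are taken as commercial.

**Retrosynthetic overview**
1. The anhydride is the only ring and is closed last: acid removes the tert-butyl esters and the dialkylmaleic half methyl ester closes by itself.
2. Key bond C2–C3: intermolecular, auxiliary-controlled Michael addition of the titanium enolate of a (Z)-alkylidene-succinyl oxazolidinone to tert-butyl acrylate (sets C3).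
3. C4=C5 (Z): Ando-type olefination of aldehyde 18 with a diaryl phosphonosuccinate that already carries the auxiliary.
4. Maleate unit: intermolecular aldol of an ester enolate with (E)-pent-2-enal, oxidation, chelation-controlled (Z)-enol triflate, methoxycarbonylation.
5. C6: Evans Michael addition of a butanoyl oxazolidinone to tert-butyl acrylate.

**Route**

Step 1
Reactants: 1 (4S)-4-benzyl-1,3-oxazolidin-2-one; 2 butanoyl chloride
Product: 4 (4S)-4-benzyl-3-butanoyl-1,3-oxazolidin-2-one, via lithium oxazolidinonide 3 (not isolated)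
Conditions: n-BuLi, THF, −78 °C; then 2, −78 → 0 °C
Reagents that add atoms: butanoyl chloride (2), CCCC(Cl)=O
Why: N-acylation of the lithiated oxazolidinone by the acid chloride (acyl substitution); no stereocentre is touched.

Step 2
Reactants: 4 (4S)-4-benzyl-3-butanoyl-1,3-oxazolidin-2-one; 5 tert-butyl acrylate
Product: 7 tert-butyl (4R)-4-{[(4S)-4-benzyl-2-oxo-1,3-oxazolidin-3-yl]carbonyl}hexanoate, via chlorotitanium enolate 6 (not isolated)
Conditions: TiCl3(OiPr) (from TiCl4 and Ti(OiPr)4, 3:1), i-Pr2NEt, CH2Cl2, 0 °C; then 5, 0 °C; aq NH4Cl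
Reagents that add atoms: tert-butyl acrylate (5), C=CC(=O)OC(C)(C)C
Why: Evans asymmetric Michael addition; the chelated (Z)-titanium enolate adds to the acrylate on the face opposite the benzyl group, which sets the new centre (later C6) as R.

Step 3
Reactants: 7 tert-butyl (4R)-4-{[(4S)-4-benzyl-2-oxo-1,3-oxazolidin-3-yl]carbonyl}hexanoate
Product: 8 tert-butyl (4R)-4-(hydroxymethyl)hexanoate
Conditions: LiBH4, THF, 0 °C → rt
Reagents that add atoms: none
Why: Reductive cleavage of the activated imide carbonyl by LiBH4, which leaves the tert-butyl ester and does not enolise the stereocentre.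

Step 4
Reactants: 8 tert-butyl (4R)-4-(hydroxymethyl)hexanoate
Product: 9 tert-butyl (4R)-4-({[tert-butyl(dimethyl)silyl]oxy}methyl)hexanoate
Conditions: TBSCl, imidazole, DMF, rt
Reagents that add atoms: tert-butyl(chloro)dimethylsilane (TBSCl), CC(C)(C)[Si](C)(C)Cl
Why: Standard silylation of the primary alcohol, so that the ester can be enolised in the next step.

Step 5
Reactants: 9 tert-butyl (4R)-4-({[tert-butyl(dimethyl)silyl]oxy}methyl)hexanoate; 10 (2E)-pent-2-enal
Product: 12 tert-butyl (4E)-2-[(2R)-2-({[tert-butyl(dimethyl)silyl]oxy}methyl)butyl]-3-hydroxyhept-4-enoate (diastereomer mixture at C2/C3), via lithium ester enolate 11 (not isolated)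
Conditions: LiN(iPr)2, THF, −78 °C; then 10, −78 °C; aq NH4Cl
Reagents that add atoms: (2E)-pent-2-enal (10), CC/C=C/C=O
Why: Intermolecular aldol addition; the lithium ester enolate adds 1,2 to the enal at −78 °C, and the two new centres need no control because both become sp2 carbons of the maleate.

Step 6
Reactants: 12 the aldol adduct
Product: 13 tert-butyl (4E)-2-[(2R)-2-({[tert-butyl(dimethyl)silyl]oxy}methyl)butyl]-3-oxohept-4-enoate
Conditions: Dess–Martin periodinane, NaHCO3, CH2Cl2, 0 °C → rt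
Reagents that add atoms: none
Why: Dess–Martin oxidation of the allylic β-hydroxy ester to the β-keto ester under buffered, non-basic conditions.

Step 7
Reactants: 13 the β-keto ester
Product: 15 tert-butyl (2Z,4E)-2-[(2R)-2-({[tert-butyl(dimethyl)silyl]oxy}methyl)butyl]-3-{[(trifluoromethyl)sulfonyl]oxy}hepta-2,4-dienoate, via sodium enolate 14 (not isolated)
Conditions: NaH, Et2O, 0 °C; then Tf2O, −78 → 0 °C
Reagents that add atoms: trifluoromethanesulfonic anhydride, O=S(=O)(OS(=O)(=O)C(F)(F)F)C(F)(F)F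
Why: O-triflation of the sodium enolate; chelation of Na between the enolate oxygen and the ester carbonyl places OTf cis to CO2tBu (Z).

Step 8
Reactants: 15 the (Z)-enol triflate
Product: 16 1-tert-butyl 4-methyl (2Z)-2-[(2R)-2-({[tert-butyl(dimethyl)silyl]oxy}methyl)butyl]-3-[(1E)-but-1-en-1-yl]but-2-enedioate
Conditions: Pd(OAc)2 (5 mol %), PPh3 (10 mol %), Et3N, MeOH, DMF, CO (1 atm), 50 °C
Reagents that add atoms: carbon monoxide, [C-]#[O+]; methanol, CO
Why: Palladium-catalysed alkoxycarbonylation of the vinyl triflate proceeds with retention, so the new CO2Me ends cis to CO2tBu and the diester is a maleate.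

Step 9
Reactants: 16 the silyl ether maleate
Product: 17 1-tert-butyl 4-methyl (2Z)-3-[(1E)-but-1-en-1-yl]-2-[(2R)-2-(hydroxymethyl)butyl]but-2-enedioate
Conditions: HF·pyridine, pyridine, THF, 0 °C → rt
Reagents that add atoms: none
Why: Fluoride desilylation under buffered conditions; the ester nearest the alcohol is the tert-butyl one, which resists lactonisation.

Step 10
Reactants: 17 the primary alcohol
Product: 18 1-tert-butyl 4-methyl (2Z)-3-[(1E)-but-1-en-1-yl]-2-[(2R)-2-formylbutyl]but-2-enedioate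
Conditions: Dess–Martin periodinane, NaHCO3, CH2Cl2, 0 °C; used at once
Reagents that add atoms: none
Why: Dess–Martin oxidation gives the α-branched aldehyde without base, so the α-centre is not epimerised.

Step 11
Reactants: 19 diphenyl phosphite; 20 tert-butyl bromoacetate
Product: 21 tert-butyl (diphenoxyphosphoryl)acetate
Conditions: Et3N, CH2Cl2, 0 °C → rt
Reagents that add atoms: tert-butyl bromoacetate (20), CC(C)(C)OC(=O)CBr
Why: Michaelis–Becker-type P-alkylation of the phosphite by the bromoacetate gives the Ando-type phosphonoacetate.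

Step 12
Reactants: 22 (4R)-4-benzyl-1,3-oxazolidin-2-one; 23 bromoacetyl bromide
Product: 25 (4R)-4-benzyl-3-(bromoacetyl)-1,3-oxazolidin-2-one, via lithium oxazolidinonide 24 (not isolated)
Conditions: n-BuLi, THF, −78 °C; then 23, −78 °C
Reagents that add atoms: bromoacetyl bromide (23), BrCC(Br)=O
Why: N-acylation of the lithiated oxazolidinone at the acyl bromide, which is far more reactive than the alkyl bromide.

Step 13
Reactants: 21 tert-butyl (diphenoxyphosphoryl)acetate; 25 (4R)-4-benzyl-3-(bromoacetyl)-1,3-oxazolidin-2-one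
Product: 27 tert-butyl 4-[(4R)-4-benzyl-2-oxo-1,3-oxazolidin-3-yl]-2-(diphenoxyphosphoryl)-4-oxobutanoate (mixture at C2), via sodium phosphonoacetate 26 (not isolated)
Conditions: NaH, THF/DMF, 0 °C; then 25, 0 °C → rt
Reagents that add atoms: (4R)-4-benzyl-3-(bromoacetyl)-1,3-oxazolidin-2-one (25), BrCC(=O)N1C(=O)OC[C@H]1Cc1ccccc1
Why: SN2 C-alkylation of the soft phosphonate-stabilised carbanion by the α-bromo imide; the centre at C2 is lost again in the olefination.

Step 14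
Reactants: 18 the aldehyde; 27 the phosphonosuccinyl imide
Product: 29 1-tert-butyl 4-methyl (2Z)-2-{(2R,3Z)-6-[(4R)-4-benzyl-2-oxo-1,3-oxazolidin-3-yl]-4-(tert-butoxycarbonyl)-2-ethyl-6-oxohex-3-en-1-yl}-3-[(1E)-but-1-en-1-yl]but-2-enedioate, via sodium phosphonate anion 28 (not isolated)
Conditions: NaH, THF, 0 °C; then 18, −78 → 0 °C
Reagents that add atoms: phosphonate 27, CC(C)(C)OC(=O)C(CC(=O)N1C(=O)OC[C@H]1Cc1ccccc1)P(=O)(Oc1ccccc1)Oc1ccccc1
Why: Ando-type Z-selective Horner–Wadsworth–Emmons olefination; the diaryl phosphonate eliminates fast from the kinetic adduct, so CO2tBu ends cis to the alkyl chain (4Z) and the weakly basic anion leaves the aldehyde α-centre intact.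

Step 15
Reactants: 29 the (Z)-alkylidene-succinyl imide; 5 tert-butyl acrylate
Product: 31 1-tert-butyl 4-methyl (2Z)-2-{(2R,3Z,5R)-5-{[(4R)-4-benzyl-2-oxo-1,3-oxazolidin-3-yl]carbonyl}-4,7-bis(tert-butoxycarbonyl)-2-ethylhept-3-en-1-yl}-3-[(1E)-but-1-en-1-yl]but-2-enedioate, via chlorotitanium dienolate 30 (not isolated)
Conditions: TiCl3(OiPr) (from TiCl4 and Ti(OiPr)4, 3:1), i-Pr2NEt, CH2Cl2, −78 → 0 °C; then 5, 0 °C; aq NH4Cl
Reagents that add atoms: tert-butyl acrylate (5), C=CC(=O)OC(C)(C)C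
Why: Evans Michael addition; soft enolisation is selective for the imide, and the chelated (Z)-enolate reacts at its α-carbon on the face opposite the benzyl group of the (R)-auxiliary, which sets C3 as R and leaves the 4Z alkene in place.

Step 16
Reactants: 31 the Michael adduct
Product: 33 1,4-di-tert-butyl 3-hydrogen (3R,4Z,6R)-6-[(2Z,4E)-2-(tert-butoxycarbonyl)-3-(methoxycarbonyl)hepta-2,4-dien-1-yl]oct-4-ene-1,3,4-tricarboxylate, via lithium peroxycarboxylate 32 (not isolated)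
Conditions: LiOH·H2O, 30 % H2O2, THF/H2O (3:1), 0 °C; then aq Na2SO3; 1 M HCl to pH 3
Reagents that add atoms: hydrogen peroxide, OO
Why: Hydroperoxide cleaves the exocyclic imide carbonyl selectively (Evans auxiliary removal) at 0 °C, where the hindered esters and the α-centre survive.

Step 17
Reactants: 33 the mono-acid tetraester
Product: 35 (3R,4Z,6R)-6-({4-[(1E)-but-1-en-1-yl]-2,5-dioxo-2,5-dihydrofuran-3-yl}methyl)oct-4-ene-1,3,4-tricarboxylic acid, via half ester tetra-acid 34 (not isolated)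
Conditions: CF3CO2H/CH2Cl2 (1:1), 0 °C → rt; evaporate from toluene, 40 °C
Reagents that add atoms: none
Why: Acidolysis of the three tert-butyl esters, followed by intramolecular acyl substitution in which the freed maleic carboxyl expels methanol from the neighbouring methyl ester (dialkylmaleic half esters close spontaneously under acid); no base touches C3 or the 4Z alkene.

**Compound list**
1 | (4S)-4-benzyl-1,3-oxazolidin-2-one | O=C1N[C@@H](Cc2ccccc2)CO1 | starting material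
2 | butanoyl chloride | CCCC(Cl)=O | starting material
3 | lithium (4S)-4-benzyl-2-oxo-1,3-oxazolidin-3-ide (formed in situ) | [Li+].O=C1[N-][C@@H](Cc2ccccc2)CO1 | intermediate
4 | (4S)-4-benzyl-3-butanoyl-1,3-oxazolidin-2-one | CCCC(=O)N1C(=O)OC[C@@H]1Cc1ccccc1 | intermediate
5 | tert-butyl prop-2-enoate (tert-butyl acrylate) | C=CC(=O)OC(C)(C)C | starting material
6 | dichloro(propan-2-olato)titanium (Z)-enolate of 4 (formed in situ) | CC/C=C(\O[Ti](Cl)(Cl)OC(C)C)N1C(=O)OC[C@@H]1Cc1ccccc1 | intermediate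
7 | tert-butyl (4R)-4-{[(4S)-4-benzyl-2-oxo-1,3-oxazolidin-3-yl]carbonyl}hexanoate | CC(C)(C)OC(=O)CC[C@H](C(=O)N1C(=O)OC[C@@H]1Cc1ccccc1)CC | intermediate
8 | tert-butyl (4R)-4-(hydroxymethyl)hexanoate | CC(C)(C)OC(=O)CC[C@H](CO)CC | intermediate
9 | tert-butyl (4R)-4-({[tert-butyl(dimethyl)silyl]oxy}methyl)hexanoate | CC(C)(C)OC(=O)CC[C@H](CO[Si](C)(C)C(C)(C)C)CC | intermediate
10 | (2E)-pent-2-enal | CC/C=C/C=O | starting material
11 | lithium enolate of 9 (formed in situ) | CC(C)(C)OC(O[Li])=CC[C@H](CO[Si](C)(C)C(C)(C)C)CC | intermediate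
12 | tert-butyl (4E)-2-[(2R)-2-({[tert-butyl(dimethyl)silyl]oxy}methyl)butyl]-3-hydroxyhept-4-enoate (mixture at C2/C3) | CC/C=C/C(O)C(C[C@H](CO[Si](C)(C)C(C)(C)C)CC)C(=O)OC(C)(C)C | intermediate
13 | tert-butyl (4E)-2-[(2R)-2-({[tert-butyl(dimethyl)silyl]oxy}methyl)butyl]-3-oxohept-4-enoate | CC/C=C/C(=O)C(C[C@H](CO[Si](C)(C)C(C)(C)C)CC)C(=O)OC(C)(C)C | intermediate
14 | sodium (Z)-enolate of 13, O and CO2tBu cis (formed in situ) | [Na+].CC/C=C/C([O-])=C(\C[C@H](CO[Si](C)(C)C(C)(C)C)CC)C(=O)OC(C)(C)C | intermediate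
15 | tert-butyl (2Z,4E)-2-[(2R)-2-({[tert-butyl(dimethyl)silyl]oxy}methyl)butyl]-3-{[(trifluoromethyl)sulfonyl]oxy}hepta-2,4-dienoate | CC/C=C/C(OS(=O)(=O)C(F)(F)F)=C(\C[C@H](CO[Si](C)(C)C(C)(C)C)CC)C(=O)OC(C)(C)C | intermediate
16 | 1-tert-butyl 4-methyl (2Z)-2-[(2R)-2-({[tert-butyl(dimethyl)silyl]oxy}methyl)butyl]-3-[(1E)-but-1-en-1-yl]but-2-enedioate | CC/C=C/C(C(=O)OC)=C(\C[C@H](CO[Si](C)(C)C(C)(C)C)CC)C(=O)OC(C)(C)C | intermediate
17 | 1-tert-butyl 4-methyl (2Z)-3-[(1E)-but-1-en-1-yl]-2-[(2R)-2-(hydroxymethyl)butyl]but-2-enedioate | CC/C=C/C(C(=O)OC)=C(\C[C@H](CO)CC)C(=O)OC(C)(C)C | intermediate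
18 | 1-tert-butyl 4-methyl (2Z)-3-[(1E)-but-1-en-1-yl]-2-[(2R)-2-formylbutyl]but-2-enedioate | CC/C=C/C(C(=O)OC)=C(\C[C@H](C=O)CC)C(=O)OC(C)(C)C | intermediate
19 | diphenyl phosphite (diphenyl phosphonate) | O=[PH](Oc1ccccc1)Oc1ccccc1 | starting material
20 | tert-butyl bromoacetate | CC(C)(C)OC(=O)CBr | starting material
21 | tert-butyl (diphenoxyphosphoryl)acetate | CC(C)(C)OC(=O)CP(=O)(Oc1ccccc1)Oc1ccccc1 | intermediate
22 | (4R)-4-benzyl-1,3-oxazolidin-2-one | O=C1N[C@H](Cc2ccccc2)CO1 | starting material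
23 | bromoacetyl bromide | BrCC(Br)=O | starting material
24 | lithium (4R)-4-benzyl-2-oxo-1,3-oxazolidin-3-ide (formed in situ) | [Li+].O=C1[N-][C@H](Cc2ccccc2)CO1 | intermediate
25 | (4R)-4-benzyl-3-(bromoacetyl)-1,3-oxazolidin-2-one | BrCC(=O)N1C(=O)OC[C@H]1Cc1ccccc1 | intermediate
26 | sodium salt of 21, phosphonate-stabilised carbanion (formed in situ) | [Na+].CC(C)(C)OC(=O)[CH-]P(=O)(Oc1ccccc1)Oc1ccccc1 | intermediate
27 | tert-butyl 4-[(4R)-4-benzyl-2-oxo-1,3-oxazolidin-3-yl]-2-(diphenoxyphosphoryl)-4-oxobutanoate (mixture at C2) | CC(C)(C)OC(=O)C(CC(=O)N1C(=O)OC[C@H]1Cc1ccccc1)P(=O)(Oc1ccccc1)Oc1ccccc1 | intermediate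
28 | sodium salt of 27, carbanion at C2 (formed in situ) | [Na+].CC(C)(C)OC(=O)[C-](CC(=O)N1C(=O)OC[C@H]1Cc1ccccc1)P(=O)(Oc1ccccc1)Oc1ccccc1 | intermediate
29 | 1-tert-butyl 4-methyl (2Z)-2-{(2R,3Z)-6-[(4R)-4-benzyl-2-oxo-1,3-oxazolidin-3-yl]-4-(tert-butoxycarbonyl)-2-ethyl-6-oxohex-3-en-1-yl}-3-[(1E)-but-1-en-1-yl]but-2-enedioate | CC/C=C/C(C(=O)OC)=C(\C[C@H](/C=C(\C(=O)OC(C)(C)C)CC(=O)N1C(=O)OC[C@H]1Cc1ccccc1)CC)C(=O)OC(C)(C)C | intermediate
30 | dichloro(propan-2-olato)titanium (Z)-enolate of 29, imide enolate conjugated to the alkene (formed in situ) | CC/C=C/C(C(=O)OC)=C(\C[C@H](/C=C(\C(=O)OC(C)(C)C)/C=C(\O[Ti](Cl)(Cl)OC(C)C)N1C(=O)OC[C@H]1Cc1ccccc1)CC)C(=O)OC(C)(C)C | intermediate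
31 | 1-tert-butyl 4-methyl (2Z)-2-{(2R,3Z,5R)-5-{[(4R)-4-benzyl-2-oxo-1,3-oxazolidin-3-yl]carbonyl}-4,7-bis(tert-butoxycarbonyl)-2-ethylhept-3-en-1-yl}-3-[(1E)-but-1-en-1-yl]but-2-enedioate | CC/C=C/C(C(=O)OC)=C(\C[C@H](/C=C(\C(=O)OC(C)(C)C)[C@@H](CCC(=O)OC(C)(C)C)C(=O)N1C(=O)OC[C@H]1Cc1ccccc1)CC)C(=O)OC(C)(C)C | intermediate
32 | lithium peroxycarboxylate of 33, peracid salt at C3 (formed in situ) | [Li+].CC/C=C/C(C(=O)OC)=C(\C[C@H](/C=C(\C(=O)OC(C)(C)C)[C@@H](CCC(=O)OC(C)(C)C)C(=O)O[O-])CC)C(=O)OC(C)(C)C | intermediate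
33 | 1,4-di-tert-butyl 3-hydrogen (3R,4Z,6R)-6-[(2Z,4E)-2-(tert-butoxycarbonyl)-3-(methoxycarbonyl)hepta-2,4-dien-1-yl]oct-4-ene-1,3,4-tricarboxylate | CC/C=C/C(C(=O)OC)=C(\C[C@H](/C=C(\C(=O)OC(C)(C)C)[C@@H](CCC(=O)OC(C)(C)C)C(=O)O)CC)C(=O)OC(C)(C)C | intermediate
34 | (3R,4Z,6R)-6-[(2Z,4E)-2-carboxy-3-(methoxycarbonyl)hepta-2,4-dien-1-yl]oct-4-ene-1,3,4-tricarboxylic acid (formed in situ) | CC/C=C/C(C(=O)OC)=C(\C[C@H](/C=C(\C(=O)O)[C@@H](CCC(=O)O)C(=O)O)CC)C(=O)O | intermediate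
35 | (3R,4Z,6R)-6-({4-[(1E)-but-1-en-1-yl]-2,5-dioxo-2,5-dihydrofuran-3-yl}methyl)oct-4-ene-1,3,4-tricarboxylic acid | CC/C=C/C1=C(C[C@H](/C=C(\C(=O)O)[C@@H](CCC(=O)O)C(=O)O)CC)C(=O)OC1=O | target

**Step count**
Total: 17 steps. Longest linear sequence: 14 steps (steps 1–10, then 14–17); steps 11–13 make the olefination reagent in a side branch.

**Three steps most likely to fail, with fallbacks**

Step 14 (Z-selectivity of the olefination with the branched, imide-bearing phosphonate). The fallback sets out from aldehyde 18 and comes back at 29. The succinyl arm is attached only after the alkene is made. Phosphonate 21 is brominated (NaH, THF, 0 °C; then Br2, −78 °C) to tert-butyl bromo(diphenoxyphosphoryl)acetate F1. Its sodium salt condenses with 18 (THF, −78 °C) to give the (E)-2-bromo enoate F2, in which CO2tBu is cis to the alkyl chain; any geometric isomer is separated here. Cross-coupling of F2 with the Reformatsky reagent made from 25 and Zn (Pd(PPh3)4, THF, 40 °C) replaces Br by the CH2C(O)N-oxazolidinone arm with retention and gives 29.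

Step 15 (Michael addition of a conjugated titanium enolate in the presence of several Lewis-basic esters). The fallback sets out from 29 and comes back at 31. The sodium enolate of 29 (NaN(SiMe3)2, THF, −78 °C) is alkylated with allyl iodide, in the same facial sense, to give the C3-allyl imide F3. Hydroboration of the terminal alkene alone (9-BBN, THF; then NaBO3·4H2O) gives the primary alcohol F4. Oxidation (TEMPO, PhI(OAc)2, MeCN/H2O) gives the carboxylic acid F5. Esterification with tert-butyl 2,2,2-trichloroacetimidate (BF3·OEt2 cat., CH2Cl2/cyclohexane) gives 31.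

Step 16 (peroxide cleavage of a hindered imide next to electron-poor alkenes). The fallback sets out from 31 and comes back at 35. Transesterification with lithium 4-methoxybenzyl oxide (from 4-methoxybenzyl alcohol and n-BuLi, THF, 0 °C) removes the auxiliary without peroxide and gives the 4-methoxybenzyl ester F6. CF3CO2H/CH2Cl2 with anisole then cleaves the 4-methoxybenzyl and tert-butyl esters together and, through half ester 34, gives 35.

**Further compounds**
F1 | step 14 | tert-butyl bromo(diphenoxyphosphoryl)acetate | CC(C)(C)OC(=O)C(Br)P(=O)(Oc1ccccc1)Oc1ccccc1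
F2 | step 14 | 1-tert-butyl 4-methyl (2Z)-2-[(2R,3E)-4-bromo-4-(tert-butoxycarbonyl)-2-ethylbut-3-en-1-yl]-3-[(1E)-but-1-en-1-yl]but-2-enedioate | CC/C=C/C(C(=O)OC)=C(\C[C@H](/C=C(/Br)C(=O)OC(C)(C)C)CC)C(=O)OC(C)(C)C
F3 | step 15 | C3-allyl imide: as 31 but with prop-2-en-1-yl in place of the 2-(tert-butoxycarbonyl)ethyl group on C3 (3R) | CC/C=C/C(C(=O)OC)=C(\C[C@H](/C=C(\C(=O)OC(C)(C)C)[C@@H](CC=C)C(=O)N1C(=O)OC[C@H]1Cc1ccccc1)CC)C(=O)OC(C)(C)C
F4 | step 15 | primary alcohol: as 31 but with 3-hydroxypropyl on C3 (3R) | CC/C=C/C(C(=O)OC)=C(\C[C@H](/C=C(\C(=O)OC(C)(C)C)[C@@H](CCCO)C(=O)N1C(=O)OC[C@H]1Cc1ccccc1)CC)C(=O)OC(C)(C)C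
F5 | step 15 | carboxylic acid: as 31 but with 2-carboxyethyl on C3 (3R) | CC/C=C/C(C(=O)OC)=C(\C[C@H](/C=C(\C(=O)OC(C)(C)C)[C@@H](CCC(=O)O)C(=O)N1C(=O)OC[C@H]1Cc1ccccc1)CC)C(=O)OC(C)(C)C
F6 | step 16 | 1,4-di-tert-butyl 3-(4-methoxybenzyl) (3R,4Z,6R)-6-[(2Z,4E)-2-(tert-butoxycarbonyl)-3-(methoxycarbonyl)hepta-2,4-dien-1-yl]oct-4-ene-1,3,4-tricarboxylate | CC/C=C/C(C(=O)OC)=C(\C[C@H](/C=C(\C(=O)OC(C)(C)C)[C@@H](CCC(=O)OC(C)(C)C)C(=O)OCc1ccc(OC)cc1)CC)C(=O)OC(C)(C)C
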